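**Plan**

- Retrosynthesis: the C4 isobutyrate, the isopropenyl group (carried as a tertiary silyloxy carbinol) and the C9 acetate (α'-acetoxylation of a C8 enone) come off first. The cyclohexene is then cut at C8–C9 (alkoxide-accelerated [1,3] shift of a 2-vinylcyclobutanol) and at C5–C6 plus C9–C10 (ketene–alkene (2+2)); the cyclopentane is cut at C4–C5 (nickel-catalysed ynal cyclisation) and the chain at C1–C2 (auxiliary-controlled propargylation).
- Enabling feature: the quaternary spiro carbon C5 and its neighbour C10(H)CH3 are the two carbons of an exocyclic (Z)-ethylidene group on the cyclopentane. C6(CH3) and C9 are the terminal and central carbons of methylvinylketene, whose vinyl group (C7, C8) later widens the four-membered ring C5–C6–C9–C10 to the cyclohexene.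
- Forward order: acyclic hex-5-ynal, then the cyclopentane (C4–C5), then the spiro-cyclobutanone (C5–C6 and C9–C10), then the six-membered ring (C8–C9), then C8 oxidation, C9 acetoxylation, ester exchange at C4 and dehydration.
- Stereochemistry: C2 from an Evans alkylation, C4 from a CBS reduction, C5 and C10 together from suprafacial addition to the Z-alkene on the face anti to the C4 silyl ether, C9 from acetate delivery anti to the C10 methyl.
- The ketene-derived oxygen at C9 serves only to drive the ring expansion and is then removed: the C9 configuration left by fragmentation–recombination is not reliable, and an acyloxy group at C9 would deactivate C8–H towards allylic oxidation. The acetate is put back under steric control.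

Key step: step 11

Remark: locants C1–C10 in the text are those of the spiro[4.5]decane core of the target (C1H2, C2 side chain, C3H2, C4–O, C5 spiro, C6–CH3, C7, C8=O, C9–OAc, C10–CH3). C6 of 20 and 21 and the carbinol carbons of 14 and 21–23 are expected as epimer mixtures that converge later and are drawn without configuration.

**Route**

Step 1
Reactants: 1 pent-4-enoyl chloride; 2 (S)-4-benzyl-1,3-oxazolidin-2-one
Product: 3 (S)-4-benzyl-3-(pent-4-enoyl)-1,3-oxazolidin-2-one
Conditions: n-BuLi, THF, −78 °C; then 1, −78 → 0 °C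
Reagents that add atoms: none
Why: N-acylation of the lithiated oxazolidinone by an acid chloride (loading of the Evans auxiliary) is routine and creates no stereocentre.

Step 2
Reactants: 3 (S)-4-benzyl-3-(pent-4-enoyl)-1,3-oxazolidin-2-one; 4 3-bromoprop-1-yne
Product: 5 (S)-4-benzyl-3-[(2R)-2-(prop-2-yn-1-yl)pent-4-enoyl]-1,3-oxazolidin-2-one
Conditions: NaHMDS, THF, −78 °C; then 4 (excess), −78 → −45 °C
Reagents that add atoms: none
Why: Evans asymmetric alkylation: the chelated Z-sodium enolate is propargylated on the face opposite the benzyl group, which sets C2 and installs the arm that becomes C1, C5 and C10.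

Step 3
Reactants: 5 (S)-4-benzyl-3-[(2R)-2-(prop-2-yn-1-yl)pent-4-enoyl]-1,3-oxazolidin-2-one
Product: 6 methyl (2R)-2-(prop-2-yn-1-yl)pent-4-enoate
Conditions: NaOMe (cat.), MeOH/THF, 0 °C
Reagents that add atoms: methanol, CO
Why: Methoxide transesterification of the N-acyl oxazolidinone cleaves the exocyclic carbonyl and releases the auxiliary; at 0 °C the α-stereocentre should not epimerise.

Step 4
Reactants: 6 methyl (2R)-2-(prop-2-yn-1-yl)pent-4-enoate; 7 methylmagnesium bromide
Product: 9 (3R)-2-methyl-3-(prop-2-yn-1-yl)hex-5-en-2-ol, via methyl ketone 8 (not isolated)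
Conditions: 7 (4 equiv), THF, −20 °C → rt; aq. NH4Cl
Reagents that add atoms: none
Why: Double Grignard addition to the ester gives the tertiary carbinol that masks the isopropenyl group; the transient ketone is consumed faster than it enolises, and the equivalent used by the alkyne C–H is returned on work-up.

Step 5
Reactants: 9 (3R)-2-methyl-3-(prop-2-yn-1-yl)hex-5-en-2-ol
Product: 10 triethyl{[(3R)-2-methyl-3-(prop-2-yn-1-yl)hex-5-en-2-yl]oxy}silane
Conditions: TESOTf, 2,6-lutidine, CH2Cl2, 0 °C
Reagents that add atoms: triethylsilyl trifluoromethanesulfonate, CC[Si](CC)(CC)OS(=O)(=O)C(F)(F)F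
Why: Silyl triflate/lutidine silylation of a tertiary alcohol; the TES ether keeps the C2 side chain inert to ketene, hydride and potassium hydride.

Step 6
Reactants: 10 triethyl{[(3R)-2-methyl-3-(prop-2-yn-1-yl)hex-5-en-2-yl]oxy}silane
Product: 12 (3S)-3-[2-(triethylsilyloxy)propan-2-yl]hex-5-ynal, via vicinal diol 11 (not isolated)
Conditions: OsO4 (cat.), NaIO4, 2,6-lutidine, dioxane/H2O, rt
Reagents that add atoms: osmium tetroxide, O=[Os](=O)(=O)=O; sodium periodate, [Na+].[O-]I(=O)(=O)=O
Why: Lemieux–Johnson oxidation: osmium tetroxide dihydroxylates the terminal alkene much faster than the alkyne and periodate cleaves the diol to the aldehyde that becomes C4.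

Step 7
Reactants: 12 (3S)-3-[2-(triethylsilyloxy)propan-2-yl]hex-5-ynal; 13 dimethylzinc
Product: 14 (4S,Z)-2-ethylidene-4-[2-(triethylsilyloxy)propan-2-yl]cyclopentan-1-ol (C1 epimers)
Conditions: Ni(cod)2 (10 mol %), 13 (2.5 equiv), THF, 0 °C; aq. NH4Cl
Reagents that add atoms: none
Why: Nickel(0)-catalysed alkylative cyclisation of an ynal with an organozinc: oxidative cyclisation gives an oxanickelacyclopentene (five-membered carbocycle closed exo at C4–C5), and methyl transfer from zinc followed by reductive elimination places the methyl on C10 cis to C4, so the Z-alkene follows from the mechanism; the C4 carbinol is expected as an epimer mixture, which steps 8 and 9 correct.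

Step 8
Reactants: 14 (4S,Z)-2-ethylidene-4-[2-(triethylsilyloxy)propan-2-yl]cyclopentan-1-ol (C1 epimers)
Product: 15 (4S,Z)-2-ethylidene-4-[2-(triethylsilyloxy)propan-2-yl]cyclopentan-1-one
Conditions: Dess–Martin periodinane, NaHCO3, CH2Cl2, 0 °C
Reagents that add atoms: none
Why: Buffered Dess–Martin oxidation converges both carbinol epimers to one enone under neutral conditions that should leave the less stable Z-ethylidene geometry intact.

Step 9
Reactants: 15 (4S,Z)-2-ethylidene-4-[2-(triethylsilyloxy)propan-2-yl]cyclopentan-1-one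
Product: 16 (1R,4S,Z)-2-ethylidene-4-[2-(triethylsilyloxy)propan-2-yl]cyclopentan-1-ol
Conditions: (S)-Me-CBS (0.2 equiv), catecholborane, toluene, −78 °C
Reagents that add atoms: none
Why: Corey–Bakshi–Shibata reduction: with the alkylidene-bearing side as the large group the (S)-oxazaborolidine delivers hydride to give the 1R carbinol (C4, trans to the C2 side chain) by reagent control, independent of the weak 1,3-substrate bias.

Step 10
Reactants: 16 (1R,4S,Z)-2-ethylidene-4-[2-(triethylsilyloxy)propan-2-yl]cyclopentan-1-ol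
Product: 17 tert-butyl{[(1R,4S,Z)-2-ethylidene-4-[2-(triethylsilyloxy)propan-2-yl]cyclopentyl]oxy}dimethylsilane
Conditions: TBSOTf, 2,6-lutidine, CH2Cl2, −78 °C
Reagents that add atoms: tert-butyldimethylsilyl trifluoromethanesulfonate, CC(C)(C)[Si](C)(C)OS(=O)(=O)C(F)(F)F
Why: Silylation of the allylic alcohol; the bulky TBS ether is both the protecting group and the element that shields one alkene face in step 11.

Step 11
Reactants: 17 tert-butyl{[(1R,4S,Z)-2-ethylidene-4-[2-(triethylsilyloxy)propan-2-yl]cyclopentyl]oxy}dimethylsilane; 18 (E)-2-methylbut-2-enoyl chloride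
Product: 20 (3S,4R,5R,7S)-5-(tert-butyldimethylsilyloxy)-1-ethenyl-1,3-dimethyl-7-[2-(triethylsilyloxy)propan-2-yl]spiro[3.4]octan-2-one (C1 epimers), via methylvinylketene 19 (not isolated)
Conditions: 18 (3 equiv), Et3N, CH2Cl2, rt; then 17, EtAlCl2 (hexanes), −78 → −40 °C
Reagents that add atoms: none
Why: Lewis acid-promoted ketene–alkene (2+2) cycloaddition, closest to EtAlCl2-promoted additions of in situ generated disubstituted ketenes to unactivated alkenes and to thermal vinylketene–alkene additions: dehydrochlorination of 18 gives methylvinylketene 19, whose aluminium-bound central carbon C9 is attacked by the less substituted alkene carbon C10, and the cation developing at C5 is captured by the ketene terminus C6. The four-membered ring thus closes asynchronously (C9–C10 first, then C5–C6) as a spiro-cyclobutanone with the carbonyl next to C10. Addition is suprafacial on the alkene, so the Z geometry fixes the C10 methyl cis to C4, and C5 is set by attack on the face anti to the C4–OTBS group, which allylic 1,3-strain with the Z-methyl turns pseudo-axial over one face. The step needs this facial selectivity and the C9-to-C10 regiochemistry; the first rests on the adjacent silyl ether outweighing the remote, pseudo-equatorial C2 side chain, the second on cation stabilisation at the disubstituted carbon C5. The C6 configuration is irrelevant because C6 becomes sp2 in step 13, and the isopropenyl group is carried as a tertiary silyl ether so that C5=C10 is the only ketenophile.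

Step 12
Reactants: 20 (3S,4R,5R,7S)-5-(tert-butyldimethylsilyloxy)-1-ethenyl-1,3-dimethyl-7-[2-(triethylsilyloxy)propan-2-yl]spiro[3.4]octan-2-one (C1 epimers)
Product: 21 (3S,4R,5R,7S)-5-(tert-butyldimethylsilyloxy)-1-ethenyl-1,3-dimethyl-7-[2-(triethylsilyloxy)propan-2-yl]spiro[3.4]octan-2-ol (C1 and C2 epimers)
Conditions: NaBH4, MeOH/THF, 0 °C
Reagents that add atoms: none
Why: Borohydride reduction of a strained cyclobutanone; hydride should enter anti to the C10 methyl, but either carbinol epimer serves in step 13.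

Step 13
Reactants: 21 (3S,4R,5R,7S)-5-(tert-butyldimethylsilyloxy)-1-ethenyl-1,3-dimethyl-7-[2-(triethylsilyloxy)propan-2-yl]spiro[3.4]octan-2-ol (C1 and C2 epimers)
Product: 23 O-[(2S,4R,5R,10S)-4-(tert-butyldimethylsilyloxy)-6,10-dimethyl-2-[2-(triethylsilyloxy)propan-2-yl]spiro[4.5]dec-6-en-9-yl] S-methyl carbonodithioate (C9 epimers), via potassium cyclohexenolate 22 (not isolated)
Conditions: KH, 18-crown-6, THF, 0 °C → rt; then CS2; then MeI, 0 °C
Reagents that add atoms: carbon disulfide, S=C=S; iodomethane, CI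
Why: Alkoxide-accelerated vinylcyclobutane rearrangement: the potassium alkoxide cleaves C6–C9 to an aldehyde/allyl-anion pair that recloses at the vinyl terminus C8 (net [1,3] shift, six-membered ring with C6=C7), and the new alkoxide 22 is trapped in the same flask as the xanthate; the C9 configuration does not matter because C9 is deoxygenated next.

Step 14
Reactants: 23 O-[(2S,4R,5R,10S)-4-(tert-butyldimethylsilyloxy)-6,10-dimethyl-2-[2-(triethylsilyloxy)propan-2-yl]spiro[4.5]dec-6-en-9-yl] S-methyl carbonodithioate (C9 epimers)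
Product: 24 tert-butyl{[(2S,4R,5R,10R)-6,10-dimethyl-2-[2-(triethylsilyloxy)propan-2-yl]spiro[4.5]dec-6-en-4-yl]oxy}dimethylsilane
Conditions: Bu3SnH, AIBN, toluene, 100 °C
Reagents that add atoms: none
Why: Barton–McCombie deoxygenation of a secondary xanthate; the homoallylic C9 radical should be reduced by the stannane faster than it can add reversibly to C6=C7.

Step 15
Reactants: 24 tert-butyl{[(2S,4R,5R,10R)-6,10-dimethyl-2-[2-(triethylsilyloxy)propan-2-yl]spiro[4.5]dec-6-en-4-yl]oxy}dimethylsilane
Product: 25 (2S,4R,5R,10R)-4-(tert-butyldimethylsilyloxy)-6,10-dimethyl-2-[2-(triethylsilyloxy)propan-2-yl]spiro[4.5]dec-6-en-8-one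
Conditions: CrO3, 3,5-dimethylpyrazole, CH2Cl2, −20 °C
Reagents that add atoms: chromium trioxide, O=[Cr](=O)=O
Why: Allylic oxidation with the chromium trioxide–3,5-dimethylpyrazole complex: C8 is the only allylic methylene (C5 is quaternary) and no longer carries a deactivating oxygen neighbour, so the C6=C7–C8=O enone should form.

Step 16
Reactants: 25 (2S,4R,5R,10R)-4-(tert-butyldimethylsilyloxy)-6,10-dimethyl-2-[2-(triethylsilyloxy)propan-2-yl]spiro[4.5]dec-6-en-8-one
Product: 26 (2S,4R,5R,9R,10S)-4-(tert-butyldimethylsilyloxy)-6,10-dimethyl-8-oxo-2-[2-(triethylsilyloxy)propan-2-yl]spiro[4.5]dec-6-en-9-yl acetate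
Conditions: Mn(OAc)3·2H2O, benzene, reflux (Dean–Stark)
Reagents that add atoms: manganese(III) acetate, CC(=O)O[Mn](OC(C)=O)OC(C)=O
Why: Manganese(III) acetate α'-acetoxylation of an enone: the manganese enolate transfers acetate to C9 on the face anti to both the C10 methyl and the C4 branch of the spiro centre, which should give the 9,10-trans acetate.

Step 17
Reactants: 26 (2S,4R,5R,9R,10S)-4-(tert-butyldimethylsilyloxy)-6,10-dimethyl-8-oxo-2-[2-(triethylsilyloxy)propan-2-yl]spiro[4.5]dec-6-en-9-yl acetate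
Product: 27 (2S,4R,5R,9R,10S)-4-hydroxy-2-(2-hydroxypropan-2-yl)-6,10-dimethyl-8-oxospiro[4.5]dec-6-en-9-yl acetate
Conditions: aq. HF (48 %), MeCN, 0 °C → rt
Reagents that add atoms: none
Why: Fluoride-driven cleavage of both silyl ethers under acidic conditions, which should neither epimerise nor migrate the α-acetoxy ketone.

Step 18
Reactants: 27 (2S,4R,5R,9R,10S)-4-hydroxy-2-(2-hydroxypropan-2-yl)-6,10-dimethyl-8-oxospiro[4.5]dec-6-en-9-yl acetate
Product: 28 (2S,4R,5R,9R,10S)-9-acetoxy-2-(2-hydroxypropan-2-yl)-6,10-dimethyl-8-oxospiro[4.5]dec-6-en-4-yl 2-methylpropanoate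
Conditions: (i-PrCO)2O, DMAP, pyridine, CH2Cl2, rt
Reagents that add atoms: isobutyric anhydride, CC(C)C(=O)OC(=O)C(C)C
Why: DMAP-catalysed acyl transfer: the secondary C4 alcohol is esterified while the tertiary carbinol stays free.

Step 19
Reactants: 28 (2S,4R,5R,9R,10S)-9-acetoxy-2-(2-hydroxypropan-2-yl)-6,10-dimethyl-8-oxospiro[4.5]dec-6-en-4-yl 2-methylpropanoate
Product: 30 (2S,4R,5R,9R,10S)-9-acetoxy-6,10-dimethyl-8-oxo-2-(prop-1-en-2-yl)spiro[4.5]dec-6-en-4-yl 2-methylpropanoate, via Burgess sulfamate salt 29 (not isolated)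
Conditions: Burgess reagent, benzene, 50 °C
Reagents that add atoms: none
Why: Burgess dehydration: syn-elimination from the tertiary sulfamate can take one of six methyl hydrogens or the single hindered ring methine, which should favour the isopropenyl over the isopropylidene isomer; esters and enone are inert.

**Compound list**

1 | pent-4-enoyl chloride | C=CCCC(=O)Cl | starting material
2 | (S)-4-benzyl-1,3-oxazolidin-2-one | O=C1N[C@@H](Cc2ccccc2)CO1 | starting material
3 | (S)-4-benzyl-3-(pent-4-enoyl)-1,3-oxazolidin-2-one | C=CCCC(=O)N1[C@@H](Cc2ccccc2)COC1=O | intermediate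
4 | 3-bromoprop-1-yne (propargyl bromide) | C#CCBr | starting material
5 | (S)-4-benzyl-3-[(2R)-2-(prop-2-yn-1-yl)pent-4-enoyl]-1,3-oxazolidin-2-one | C=CC[C@H](CC#C)C(=O)N1[C@@H](Cc2ccccc2)COC1=O | intermediate
6 | methyl (2R)-2-(prop-2-yn-1-yl)pent-4-enoate | C=CC[C@H](CC#C)C(=O)OC | intermediate
7 | methylmagnesium bromide | C[Mg]Br | starting material
8 | (3R)-3-(prop-2-yn-1-yl)hex-5-en-2-one | C=CC[C@H](CC#C)C(C)=O | intermediate (not isolated)
9 | (3R)-2-methyl-3-(prop-2-yn-1-yl)hex-5-en-2-ol | C=CC[C@H](CC#C)C(C)(C)O | intermediate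
10 | triethyl{[(3R)-2-methyl-3-(prop-2-yn-1-yl)hex-5-en-2-yl]oxy}silane | C=CC[C@H](CC#C)C(C)(C)O[Si](CC)(CC)CC | intermediate
11 | (4S)-5-methyl-4-(prop-2-yn-1-yl)-5-(triethylsilyloxy)hexane-1,2-diol (C2 epimers) | OCC(O)C[C@H](CC#C)C(C)(C)O[Si](CC)(CC)CC | intermediate (not isolated)
12 | (3S)-3-[2-(triethylsilyloxy)propan-2-yl]hex-5-ynal | O=CC[C@H](CC#C)C(C)(C)O[Si](CC)(CC)CC | intermediate
13 | dimethylzinc | C[Zn]C | starting material
14 | (4S,Z)-2-ethylidene-4-[2-(triethylsilyloxy)propan-2-yl]cyclopentan-1-ol (C1 epimers) | CC(C)(O[Si](CC)(CC)CC)[C@@H]1CC(O)/C(C1)=C\C | intermediate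
15 | (4S,Z)-2-ethylidene-4-[2-(triethylsilyloxy)propan-2-yl]cyclopentan-1-one | CC(C)(O[Si](CC)(CC)CC)[C@@H]1CC(=O)/C(C1)=C\C | intermediate
16 | (1R,4S,Z)-2-ethylidene-4-[2-(triethylsilyloxy)propan-2-yl]cyclopentan-1-ol | CC(C)(O[Si](CC)(CC)CC)[C@@H]1C[C@@H](O)/C(C1)=C\C | intermediate
17 | tert-butyl{[(1R,4S,Z)-2-ethylidene-4-[2-(triethylsilyloxy)propan-2-yl]cyclopentyl]oxy}dimethylsilane | CC(C)(O[Si](CC)(CC)CC)[C@@H]1C[C@@H](O[Si](C)(C)C(C)(C)C)/C(C1)=C\C | intermediate
18 | (E)-2-methylbut-2-enoyl chloride (tigloyl chloride) | C/C=C(\C)C(=O)Cl | starting material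
19 | 2-methylbuta-1,3-dien-1-one (methylvinylketene) | C=CC(C)=C=O | intermediate (not isolated)
20 | (3S,4R,5R,7S)-5-(tert-butyldimethylsilyloxy)-1-ethenyl-1,3-dimethyl-7-[2-(triethylsilyloxy)propan-2-yl]spiro[3.4]octan-2-one (C1 epimers) | CC(C)(O[Si](CC)(CC)CC)[C@@H]1C[C@@H](O[Si](C)(C)C(C)(C)C)[C@@]2(C1)C(C)(C=C)C(=O)[C@H]2C | intermediate
21 | (3S,4R,5R,7S)-5-(tert-butyldimethylsilyloxy)-1-ethenyl-1,3-dimethyl-7-[2-(triethylsilyloxy)propan-2-yl]spiro[3.4]octan-2-ol (C1 and C2 epimers) | CC(C)(O[Si](CC)(CC)CC)[C@@H]1C[C@@H](O[Si](C)(C)C(C)(C)C)[C@@]2(C1)C(C)(C=C)C(O)[C@H]2C | intermediate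
22 | potassium (2S,4R,5R,10S)-4-(tert-butyldimethylsilyloxy)-6,10-dimethyl-2-[2-(triethylsilyloxy)propan-2-yl]spiro[4.5]dec-6-en-9-olate (C9 epimers) | CC(C)(O[Si](CC)(CC)CC)[C@@H]1C[C@@H](O[Si](C)(C)C(C)(C)C)[C@@]2(C1)C(C)=CCC([O-])[C@H]2C.[K+] | intermediate (not isolated)
23 | O-[(2S,4R,5R,10S)-4-(tert-butyldimethylsilyloxy)-6,10-dimethyl-2-[2-(triethylsilyloxy)propan-2-yl]spiro[4.5]dec-6-en-9-yl] S-methyl carbonodithioate (C9 epimers) | CC(C)(O[Si](CC)(CC)CC)[C@@H]1C[C@@H](O[Si](C)(C)C(C)(C)C)[C@@]2(C1)C(C)=CCC(OC(=S)SC)[C@H]2C | intermediate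
24 | tert-butyl{[(2S,4R,5R,10R)-6,10-dimethyl-2-[2-(triethylsilyloxy)propan-2-yl]spiro[4.5]dec-6-en-4-yl]oxy}dimethylsilane | CC(C)(O[Si](CC)(CC)CC)[C@@H]1C[C@@H](O[Si](C)(C)C(C)(C)C)[C@@]2(C1)C(C)=CCC[C@H]2C | intermediate
25 | (2S,4R,5R,10R)-4-(tert-butyldimethylsilyloxy)-6,10-dimethyl-2-[2-(triethylsilyloxy)propan-2-yl]spiro[4.5]dec-6-en-8-one | CC(C)(O[Si](CC)(CC)CC)[C@@H]1C[C@@H](O[Si](C)(C)C(C)(C)C)[C@@]2(C1)C(C)=CC(=O)C[C@H]2C | intermediate
26 | (2S,4R,5R,9R,10S)-4-(tert-butyldimethylsilyloxy)-6,10-dimethyl-8-oxo-2-[2-(triethylsilyloxy)propan-2-yl]spiro[4.5]dec-6-en-9-yl acetate | CC(C)(O[Si](CC)(CC)CC)[C@@H]1C[C@@H](O[Si](C)(C)C(C)(C)C)[C@@]2(C1)C(C)=CC(=O)[C@H](OC(C)=O)[C@H]2C | intermediate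
27 | (2S,4R,5R,9R,10S)-4-hydroxy-2-(2-hydroxypropan-2-yl)-6,10-dimethyl-8-oxospiro[4.5]dec-6-en-9-yl acetate | CC(C)(O)[C@@H]1C[C@@H](O)[C@@]2(C1)C(C)=CC(=O)[C@H](OC(C)=O)[C@H]2C | intermediate
28 | (2S,4R,5R,9R,10S)-9-acetoxy-2-(2-hydroxypropan-2-yl)-6,10-dimethyl-8-oxospiro[4.5]dec-6-en-4-yl 2-methylpropanoate | CC(C)(O)[C@@H]1C[C@@H](OC(=O)C(C)C)[C@@]2(C1)C(C)=CC(=O)[C@H](OC(C)=O)[C@H]2C | intermediate
29 | triethylammonium salt of the N-(methoxycarbonyl)sulfamate ester of 28 at the tertiary carbinol | CC[NH+](CC)CC.COC(=O)[N-]S(=O)(=O)OC(C)(C)[C@@H]1C[C@@H](OC(=O)C(C)C)[C@@]2(C1)C(C)=CC(=O)[C@H](OC(C)=O)[C@H]2C | intermediate (not isolated)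
30 | (2S,4R,5R,9R,10S)-9-acetoxy-6,10-dimethyl-8-oxo-2-(prop-1-en-2-yl)spiro[4.5]dec-6-en-4-yl 2-methylpropanoate | C=C(C)[C@@H]1C[C@@H](OC(=O)C(C)C)[C@@]2(C1)C(C)=CC(=O)[C@H](OC(C)=O)[C@H]2C | target

**Step count and risks**

Total step count: 19. Longest linear sequence: 19 steps (1 and 2 to 30); the route is fully linear.

Steps most likely to fail:

1. Step 11. The trisubstituted alkene with an allylic silyl ether may react more slowly than the ketene oligomerises. The C2 side chain, which lies on the face that must be attacked, may erode the facial selectivity, and the Lewis acid may ionise the tertiary silyl ether. Fallback, from 17 to 20: a keteniminium–alkene (2+2), which uses a far more electrophilic cumulene without an aluminium Lewis acid. Commercial 2-methylbut-3-enoic acid is coupled with dimethylamine to N,N,2-trimethylbut-3-enamide F1. Triflic anhydride and 2,4,6-collidine in 1,2-dichloroethane convert it into the vinylketeniminium triflate F2, which should add to 17 with the same regiochemistry and facial preference to give the cyclobutaniminium triflate F3. Aqueous bicarbonate hydrolysis of F3 returns to the route at 20.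

2. Step 13. The alkoxide may fragment without reclosing (proton transfer from the enolisable C10–H aldehyde to the allyl anion gives a ring-opened product or epimerises C10). Silyl migration from O4 to O9 and incomplete trapping of the hindered alkoxide by carbon disulfide are further possibilities. Fallback, from 20 to 23: a neutral photochemical 1,3-acyl shift of the β,γ-unsaturated cyclobutanone (direct irradiation near 300 nm in benzene) should give the ring-expanded cyclohex-3-enone F4 without any anionic intermediate. Sodium borohydride reduces it to the cyclohexenol F5, and sodium hydride, carbon disulfide and iodomethane convert F5 into xanthate 23.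

3. Step 16. Acetate transfer from manganese may show poor diastereoselectivity at C9, and the hot, slightly acidic medium may cleave the tertiary silyl ether or over-oxidise. Fallback, from 25 to 26: enolate chemistry in place of the manganese oxidation. Kinetic deprotonation at C9 with LDA and trapping with chlorotrimethylsilane at −78 °C gives the cross-conjugated silyl dienol ether F6. Rubottom oxidation with buffered mCPBA, which attacks anti to the C10 methyl, followed by mild acidic desilylation gives the α'-hydroxy enone F7. Acetic anhydride, pyridine and DMAP convert F7 into 26.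

**Further compounds**

F1 | step 11 | N,N,2-trimethylbut-3-enamide | C=CC(C)C(=O)N(C)C
F2 | step 11 | N-methyl-N-(2-methylbuta-1,3-dien-1-ylidene)methanaminium trifluoromethanesulfonate | C=CC(C)=C=[N+](C)C.[O-]S(=O)(=O)C(F)(F)F
F3 | step 11 | N,N-dimethyl iminium trifluoromethanesulfonate of cyclobutanone 20 (C=N+Me2 in place of C=O) | CC(C)(O[Si](CC)(CC)CC)[C@@H]1C[C@@H](O[Si](C)(C)C(C)(C)C)[C@@]2(C1)C(C)(C=C)C(=[N+](C)C)[C@H]2C.[O-]S(=O)(=O)C(F)(F)F
F4 | step 13 | (2S,4R,5R,10S)-4-(tert-butyldimethylsilyloxy)-6,10-dimethyl-2-[2-(triethylsilyloxy)propan-2-yl]spiro[4.5]dec-6-en-9-one | CC(C)(O[Si](CC)(CC)CC)[C@@H]1C[C@@H](O[Si](C)(C)C(C)(C)C)[C@@]2(C1)C(C)=CCC(=O)[C@H]2C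
F5 | step 13 | (2S,4R,5R,10S)-4-(tert-butyldimethylsilyloxy)-6,10-dimethyl-2-[2-(triethylsilyloxy)propan-2-yl]spiro[4.5]dec-6-en-9-ol (C9 epimers) | CC(C)(O[Si](CC)(CC)CC)[C@@H]1C[C@@H](O[Si](C)(C)C(C)(C)C)[C@@]2(C1)C(C)=CCC(O)[C@H]2C
F6 | step 16 | tert-butyl{[(2S,4R,5R,10R)-6,10-dimethyl-2-[2-(triethylsilyloxy)propan-2-yl]-8-(trimethylsilyloxy)spiro[4.5]deca-6,8-dien-4-yl]oxy}dimethylsilane | CC(C)(O[Si](CC)(CC)CC)[C@@H]1C[C@@H](O[Si](C)(C)C(C)(C)C)[C@@]2(C1)C(C)=CC(O[Si](C)(C)C)=C[C@H]2C
F7 | step 16 | (2S,4R,5R,9R,10S)-4-(tert-butyldimethylsilyloxy)-9-hydroxy-6,10-dimethyl-2-[2-(triethylsilyloxy)propan-2-yl]spiro[4.5]dec-6-en-8-one | CC(C)(O[Si](CC)(CC)CC)[C@@H]1C[C@@H](O[Si](C)(C)C(C)(C)C)[C@@]2(C1)C(C)=CC(=O)[C@H](O)[C@H]2C
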